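**Strategy.** Everything rests on cutting the C5'–C6' bond (side chain numbered from benzylic C1'), i.e. the bond between the carbinol carbon and the vinylic CH of the C6'=C7' olefin. The key step is a ligand-controlled asymmetric Nozaki–Hiyama–Kishi coupling: the (E)-alkenyl iodide C6'–C16', carrying its primary allylic alcohol free, adds to the β,γ-unsaturated aldehyde C1'–C5' that bears the bis-silylated methylhydroquinone ring. One operation forms the bond, keeps the E-olefin and sets the only stereocentre, C5' (S). The feature exploited is the secondary allylic alcohol C5' beside the (E)-trisubstituted C6'=C7' olefin; that olefin and C2'=C3' both arise from methylalumination of terminal alkynes.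

Key step: step 13

Assumption: in step 13 the ligand enantiomer is the one that delivers the alkenyl group to the Re face of aldehyde 20 (this gives 5'S). The sense of induction of the tert-leucinol-derived oxazoline–sulfonamide is to be established in a trial coupling.

**Route**

Step 1
Reactants: 1 geranyl bromide; 2 1-(trimethylsilyl)propyne
Product: 4 trimethyl[(5E)-6,10-dimethylundeca-5,9-dien-1-yn-1-yl]silane, via lithiated silylpropyne 3 (not isolated)
Conditions: n-BuLi, THF, −78 °C; then 1, −78 °C → rt
Reagents that add atoms: none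
Why: Propargylic lithiation of 2 and SN2 alkylation of the primary allylic bromide (the silyl group steers attack to the propargylic terminus) should extend the chain by three carbons without touching the E-olefin.

Step 2
Reactants: 4 silyl dienyne
Product: 5 (2E,6E)-2,6-dimethyl-11-(trimethylsilyl)undeca-2,6-dien-10-yn-1-ol
Conditions: SeO2 (cat.), t-BuOOH, salicylic acid (cat.), CH2Cl2, 0 °C → rt
Reagents that add atoms: selenium dioxide, O=[Se]=O (delivers the oxygen); tert-butyl hydroperoxide, CC(C)(C)OO (restores the selenium oxidant)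
Why: Riley-type allylic oxidation (ene reaction, then [2,3]-sigmatropic shift) should attack the terminal isopropylidene group at its (E)-methyl and give the (E)-allylic alcohol, with the silyl cap keeping the alkyne inert.

Step 3
Reactants: 5 silyl alkynol
Product: 6 (2E,6E)-2,6-dimethylundeca-2,6-dien-10-yn-1-ol
Conditions: K2CO3, MeOH, rt
Reagents that add atoms: none
Why: Base-catalysed methanolysis of the alkynyl C–Si bond should free the terminal alkyne while alcohol and olefins stay untouched.

Step 4
Reactants: 6 alkynol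
Product: 8 (2E,6E,10E)-11-iodo-2,6,10-trimethylundeca-2,6,10-trien-1-ol, via alkenylalane 7 (not isolated)
Conditions: AlMe3 (3.5 equiv), Cp2ZrCl2 (0.3 equiv), CH2Cl2, 0 °C → rt; then I2, THF, −30 → 0 °C; aq. Rochelle salt/Na2S2O3 work-up
Reagents that add atoms: trimethylaluminium, C[Al](C)C; iodine, II
Why: Zr-catalysed methylalumination (Negishi carboalumination) adds Me and Al syn with Al on the terminal carbon, the alcohol riding as its aluminium alkoxide, and iodinolysis of the C–Al bond with retention should give the (E)-iodide.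

Step 5
Reactants: 9 4-(tert-butyldimethylsilyloxy)but-1-yne
Product: 11 (2E)-5-(tert-butyldimethylsilyloxy)-3-methylpent-2-en-1-ol, via alkenylalane 10 (not isolated)
Conditions: AlMe3 (2 equiv), Cp2ZrCl2 (0.2 equiv), CH2Cl2, rt; then n-BuLi, THF, −78 → 0 °C; (CH2O)n, rt
Reagents that add atoms: trimethylaluminium, C[Al](C)C; formaldehyde (as paraformaldehyde), C=O
Why: Negishi carboalumination (syn, Al terminal) followed by hydroxymethylation of the derived alanate with retention should give the (E)-trisubstituted allylic alcohol that becomes C1'–C5'.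

Step 6
Reactants: 11 allylic alcohol
Product: 12 [(3E)-5-bromo-3-methylpent-3-en-1-yloxy](tert-butyl)dimethylsilane
Conditions: CBr4, PPh3, CH2Cl2, 0 °C
Reagents that add atoms: carbon tetrabromide, BrC(Br)(Br)Br
Why: Appel bromination of the primary allylic alcohol is neutral and should proceed by SN2 without allylic shift or loss of the alkyl silyl ether.

Step 7
Reactants: 13 2-bromo-6-methylphenol
Product: 14 2-bromo-6-methyl-1,4-benzoquinone
Conditions: (KSO3)2NO, KH2PO4, H2O/acetone, rt
Reagents that add atoms: Fremy's salt (potassium nitrosodisulfonate), [K+].[K+].[O]N(S(=O)(=O)[O-])S(=O)(=O)[O-]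
Why: Teuber oxidation of a phenol with a free para position should place the second oxygen para to the first, fixing the 1,4-dioxygen pattern with Br and Me on either side of O1.

Step 8
Reactants: 14 bromoquinone
Product: 15 2-bromo-6-methylbenzene-1,4-diol
Conditions: Na2S2O4, EtOAc/H2O, rt
Reagents that add atoms: none
Why: Dithionite reduction of a p-quinone to the hydroquinone is fast and leaves the aryl bromide alone.

Step 9
Reactants: 15 bromohydroquinone
Product: 16 1-bromo-2,5-bis(tert-butyldimethylsilyloxy)-3-methylbenzene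
Conditions: TBSCl, imidazole, DMF, rt → 40 °C
Reagents that add atoms: tert-butyldimethylsilyl chloride, CC(C)(C)[Si](C)(C)Cl
Why: Silylation of both phenols gives ethers that survive organometallic, acidic-methanol and oxidative steps and leave under fluoride at the end without acid.

Step 10
Reactants: 16 aryl bromide; 12 allylic bromide
Product: 18 tert-butyl{[(3E)-5-[2,5-bis(tert-butyldimethylsilyloxy)-3-methylphenyl]-3-methylpent-3-en-1-yl]oxy}dimethylsilane, via aryl Grignard reagent 17 (not isolated)
Conditions: Mg, LiCl, THF, rt → 40 °C; then Li2CuCl4 (5 mol %), 12, THF, −20 → 0 °C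
Reagents that add atoms: none
Why: Copper-catalysed coupling of an aryl Grignard reagent with a primary allylic bromide should occur at the unhindered α-carbon with the E-geometry kept, and magnesium instead of lithium avoids O→C silyl migration.

Step 11
Reactants: 18 tris-silyl ether
Product: 19 (3E)-5-[2,5-bis(tert-butyldimethylsilyloxy)-3-methylphenyl]-3-methylpent-3-en-1-ol
Conditions: CSA (cat.), MeOH/CH2Cl2, 0 °C
Reagents that add atoms: none
Why: Acid-catalysed methanolysis cleaves a primary alkyl silyl ether much faster than the aryl silyl ethers, so only the C5' oxygen should be freed.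

Step 12
Reactants: 19 homoallylic alcohol
Product: 20 (3E)-5-[2,5-bis(tert-butyldimethylsilyloxy)-3-methylphenyl]-3-methylpent-3-enal
Conditions: Dess–Martin periodinane, NaHCO3, CH2Cl2, 0 °C; used at once
Reagents that add atoms: none
Why: Buffered Dess–Martin oxidation is near-neutral and should give the β,γ-unsaturated aldehyde without moving the olefin into conjugation.

Step 13
Reactants: 8 alkenyl iodide (1.3 equiv); 20 aldehyde
Product: 22 (2E,6E,10E,12S,14E)-16-[2,5-bis(tert-butyldimethylsilyloxy)-3-methylphenyl]-2,6,10,14-tetramethylhexadeca-2,6,10,14-tetraene-1,12-diol, via alkenylchromium species 21 (not isolated)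
Conditions: CrCl2 (4 equiv), tert-leucinol-derived 2-(2-methanesulfonamidoaryl)oxazoline ligand (4.4 equiv, the enantiomer that gives (S)-22, recovered), Et3N (4.4 equiv), THF, rt; then NiCl2 (0.1 equiv), 8 and 20, rt
Reagents that add atoms: none
Why: Nozaki–Hiyama–Kishi coupling: Ni(0) inserts into the C–I bond of 8, the alkenyl group passes to Cr(III) with retention of the E-geometry to give 21, and this adds to the aldehyde carbon of 20 to form the C5'–C6' bond. The closest known reaction type is the asymmetric Ni/Cr coupling of alkenyl iodides with aldehydes under chiral oxazoline–sulfonamide ligands on chromium. No ring is closed. The new stereocentre C5' is set by the chiral ligand on chromium (reagent control, Re-face addition giving S), since neither partner carries a stereocentre. The step needs chemoselectivity for the aldehyde beside a free primary allylic alcohol, two aryl silyl ethers and three other olefins, and it needs the β,γ-olefin of 20 to stay out of conjugation; the non-basic, carbonyl-selective organochromium reagent at room temperature should secure both.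

Step 14
Reactants: 22 bis-silyl ether
Product: 23 2-[(2E,5S,6E,10E,14E)-5,16-dihydroxy-3,7,11,15-tetramethylhexadeca-2,6,10,14-tetraen-1-yl]-6-methylbenzene-1,4-diol (target)
Conditions: TBAF, AcOH, THF, 0 °C, under argon; work-up with dilute aq. Na2S2O4
Reagents that add atoms: none
Why: Fluoride desilylation removes both aryl silyl ethers; acetic acid buffering and exclusion of air should protect the hydroquinone from oxidation, and the absence of acid avoids chroman formation and ionisation of the allylic alcohol.

**Compound list**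

1 | geranyl bromide, (2E)-1-bromo-3,7-dimethylocta-2,6-diene | CC(C)=CCC/C(C)=C/CBr | starting material
2 | 1-(trimethylsilyl)propyne | CC#C[Si](C)(C)C | starting material
3 | 3-lithio-1-(trimethylsilyl)propyne | [Li]CC#C[Si](C)(C)C | intermediate
4 | trimethyl[(5E)-6,10-dimethylundeca-5,9-dien-1-yn-1-yl]silane | CC(C)=CCC/C(C)=C/CCC#C[Si](C)(C)C | intermediate
5 | (2E,6E)-2,6-dimethyl-11-(trimethylsilyl)undeca-2,6-dien-10-yn-1-ol | C/C(=C\CC/C(C)=C/CCC#C[Si](C)(C)C)CO | intermediate
6 | (2E,6E)-2,6-dimethylundeca-2,6-dien-10-yn-1-ol | C/C(=C\CC/C(C)=C/CCC#C)CO | intermediate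
7 | [(1E,5E,9E)-11-(dimethylalumanyloxy)-2,6,10-trimethylundeca-1,5,9-trien-1-yl]dimethylalane | C/C(=C\CC/C(C)=C/CC/C(C)=C/[Al](C)C)CO[Al](C)C | intermediate
8 | (2E,6E,10E)-11-iodo-2,6,10-trimethylundeca-2,6,10-trien-1-ol | C/C(=C\CC/C(C)=C/CC/C(C)=C/I)CO | intermediate
9 | 4-(tert-butyldimethylsilyloxy)but-1-yne | C#CCCO[Si](C)(C)C(C)(C)C | starting material
10 | [(1E)-4-(tert-butyldimethylsilyloxy)-2-methylbut-1-en-1-yl]dimethylalane | C/C(CCO[Si](C)(C)C(C)(C)C)=C\[Al](C)C | intermediate
11 | (2E)-5-(tert-butyldimethylsilyloxy)-3-methylpent-2-en-1-ol | C/C(CCO[Si](C)(C)C(C)(C)C)=C\CO | intermediate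
12 | [(3E)-5-bromo-3-methylpent-3-en-1-yloxy](tert-butyl)dimethylsilane | C/C(CCO[Si](C)(C)C(C)(C)C)=C\CBr | intermediate
13 | 2-bromo-6-methylphenol | Cc1cccc(Br)c1O | starting material
14 | 2-bromo-6-methyl-1,4-benzoquinone | CC1=CC(=O)C=C(Br)C1=O | intermediate
15 | 2-bromo-6-methylbenzene-1,4-diol | Cc1cc(O)cc(Br)c1O | intermediate
16 | 1-bromo-2,5-bis(tert-butyldimethylsilyloxy)-3-methylbenzene | Cc1cc(O[Si](C)(C)C(C)(C)C)cc(Br)c1O[Si](C)(C)C(C)(C)C | intermediate
17 | [2,5-bis(tert-butyldimethylsilyloxy)-3-methylphenyl]magnesium bromide | Cc1cc(O[Si](C)(C)C(C)(C)C)cc([Mg]Br)c1O[Si](C)(C)C(C)(C)C | intermediate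
18 | tert-butyl{[(3E)-5-[2,5-bis(tert-butyldimethylsilyloxy)-3-methylphenyl]-3-methylpent-3-en-1-yl]oxy}dimethylsilane | C/C(CCO[Si](C)(C)C(C)(C)C)=C\Cc1cc(O[Si](C)(C)C(C)(C)C)cc(C)c1O[Si](C)(C)C(C)(C)C | intermediate
19 | (3E)-5-[2,5-bis(tert-butyldimethylsilyloxy)-3-methylphenyl]-3-methylpent-3-en-1-ol | C/C(CCO)=C\Cc1cc(O[Si](C)(C)C(C)(C)C)cc(C)c1O[Si](C)(C)C(C)(C)C | intermediate
20 | (3E)-5-[2,5-bis(tert-butyldimethylsilyloxy)-3-methylphenyl]-3-methylpent-3-enal | C/C(CC=O)=C\Cc1cc(O[Si](C)(C)C(C)(C)C)cc(C)c1O[Si](C)(C)C(C)(C)C | intermediate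
21 | [(1E,5E,9E)-11-hydroxy-2,6,10-trimethylundeca-1,5,9-trien-1-yl]chromium(III) dichloride (chiral ligand on Cr not drawn) | C/C(=C\CC/C(C)=C/CC/C(C)=C/[Cr](Cl)Cl)CO | intermediate
22 | (2E,6E,10E,12S,14E)-16-[2,5-bis(tert-butyldimethylsilyloxy)-3-methylphenyl]-2,6,10,14-tetramethylhexadeca-2,6,10,14-tetraene-1,12-diol | C/C(=C\CC/C(C)=C/CC/C(C)=C/[C@@H](O)C/C(C)=C/Cc1cc(O[Si](C)(C)C(C)(C)C)cc(C)c1O[Si](C)(C)C(C)(C)C)CO | intermediate
23 | 2-[(2E,5S,6E,10E,14E)-5,16-dihydroxy-3,7,11,15-tetramethylhexadeca-2,6,10,14-tetraen-1-yl]-6-methylbenzene-1,4-diol | C/C(=C\CC/C(C)=C/CC/C(C)=C/[C@@H](O)C/C(C)=C/Cc1cc(O)cc(C)c1O)CO | target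

**Step count and risks**

Total steps: 14. Longest linear sequence: 8 (steps 7–14, from 13). The route is convergent: steps 1–4 give iodide 8, steps 5–6 give bromide 12, steps 7–12 give aldehyde 20.

Steps most likely to fail:

1. Step 13. The facial selectivity of the ligand-bound alkenylchromium at an unbranched aldehyde may be insufficient, and the β,γ-double bond of the aldehyde may migrate into conjugation before coupling. The fallback is a lithiation–borylation that needs no aldehyde; it sets out from alcohol 19 and iodide 8 and comes back at target 23.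
   - Alcohol 19 would be carbamoylated (iPr2NCOCl, Et3N, CH2Cl2, reflux) to (3E)-5-[2,5-bis(tert-butyldimethylsilyloxy)-3-methylphenyl]-3-methylpent-3-en-1-yl N,N-diisopropylcarbamate F1.
   - Iodide 8 would be silylated (TBSCl, imidazole, DMF) to the silyl ether of the iodo trienol F2, then converted with retention by Miyaura borylation (B2pin2, PdCl2(PPh3)2, KOPh, toluene, 50 °C) into the (E)-alkenyl pinacol boronate F3.
   - Hoppe deprotonation of F1 with s-BuLi/(+)-sparteine (Et2O, −78 °C), addition of F3 and warming should give the (S)-allylic pinacol boronic ester F4. The sequence is stereoretentive borylation, then 1,2-shift of the alkenyl group from boron to carbon with inversion.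
   - Oxidation in the same flask (NaBO3·4H2O, THF/H2O) should give, with retention, the tris-silyl ether of the target F5. TBAF/AcOH then gives 23.

2. Step 2. Oxidation at the allylic positions of the internal olefin may compete with the terminal (E)-methyl, and over-oxidation to the enal may occur. The fallback builds the hydroxylated terminus by cleavage and olefination; it sets out from 4 and comes back at 6.
   - NBS in THF/H2O (0 °C) should form the terminal bromohydrin, (6E)-3-bromo-2,6-dimethyl-11-(trimethylsilyl)undec-6-en-10-yn-2-ol F6 (racemic).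
   - K2CO3/MeOH closes the epoxide and removes the alkynyl silyl group, giving 2,2-dimethyl-3-[(3E)-3-methyloct-3-en-7-yn-1-yl]oxirane F7.
   - H5IO6 (THF/H2O) cleaves the epoxide to (4E)-4-methylnon-4-en-8-ynal F8.
   - Wittig olefination with Ph3P=C(Me)CO2Et (CH2Cl2, rt) should give the E-enoate, ethyl (2E,6E)-2,6-dimethylundeca-2,6-dien-10-ynoate F9.
   - DIBAL-H (CH2Cl2, −78 °C) reduces F9 to 6.

3. Step 10. Magnesium insertion into the electron-rich bromide may be sluggish, the aryl metal may undergo O→C silyl migration, and the allylic partner may react at the γ-carbon or lose its geometry. The fallback avoids carbanions; it sets out from 16 (with 12) and comes back at 18.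
   - Pd-catalysed stannylation of 16 (Me3SnSnMe3, Pd(PPh3)4, toluene, 100 °C) gives [2,5-bis(tert-butyldimethylsilyloxy)-3-methylphenyl]trimethylstannane F10.
   - Stille coupling of F10 with bromide 12 (Pd2(dba)3, AsPh3, THF, 50 °C) should join the aryl group to the less substituted allyl terminus under neutral conditions and give 18.

Further compounds

F1 | step 13 | (3E)-5-[2,5-bis(tert-butyldimethylsilyloxy)-3-methylphenyl]-3-methylpent-3-en-1-yl N,N-diisopropylcarbamate | C/C(CCOC(=O)N(C(C)C)C(C)C)=C\Cc1cc(O[Si](C)(C)C(C)(C)C)cc(C)c1O[Si](C)(C)C(C)(C)C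
F2 | step 13 | tert-butyl{[(2E,6E,10E)-11-iodo-2,6,10-trimethylundeca-2,6,10-trien-1-yl]oxy}dimethylsilane | C/C(=C\CC/C(C)=C/CC/C(C)=C/I)CO[Si](C)(C)C(C)(C)C
F3 | step 13 | tert-butyldimethyl{[(2E,6E,10E)-2,6,10-trimethyl-11-(4,4,5,5-tetramethyl-1,3,2-dioxaborolan-2-yl)undeca-2,6,10-trien-1-yl]oxy}silane | C/C(=C\CC/C(C)=C/CC/C(C)=C/B1OC(C)(C)C(C)(C)O1)CO[Si](C)(C)C(C)(C)C
F4 | step 13 | (S)-allylic pinacol boronic ester: the tris-silyl ether of the target with a pinacolatoboryl group in place of the C5' hydroxyl | C/C(=C\CC/C(C)=C/CC/C(C)=C/[C@@H](B1OC(C)(C)C(C)(C)O1)C/C(C)=C/Cc1cc(O[Si](C)(C)C(C)(C)C)cc(C)c1O[Si](C)(C)C(C)(C)C)CO[Si](C)(C)C(C)(C)C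
F5 | step 13 | (2E,5S,6E,10E,14E)-1-[2,5-bis(tert-butyldimethylsilyloxy)-3-methylphenyl]-16-(tert-butyldimethylsilyloxy)-3,7,11,15-tetramethylhexadeca-2,6,10,14-tetraen-5-ol | C/C(=C\CC/C(C)=C/CC/C(C)=C/[C@@H](O)C/C(C)=C/Cc1cc(O[Si](C)(C)C(C)(C)C)cc(C)c1O[Si](C)(C)C(C)(C)C)CO[Si](C)(C)C(C)(C)C
F6 | step 2 | (6E)-3-bromo-2,6-dimethyl-11-(trimethylsilyl)undec-6-en-10-yn-2-ol (racemic) | CC(C)(O)C(Br)CC/C(C)=C/CCC#C[Si](C)(C)C
F7 | step 2 | 2,2-dimethyl-3-[(3E)-3-methyloct-3-en-7-yn-1-yl]oxirane (racemic) | CC1(C)OC1CC/C(C)=C/CCC#C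
F8 | step 2 | (4E)-4-methylnon-4-en-8-ynal | O=CCC/C(C)=C/CCC#C
F9 | step 2 | ethyl (2E,6E)-2,6-dimethylundeca-2,6-dien-10-ynoate | CCOC(=O)/C(C)=C/CC/C(C)=C/CCC#C
F10 | step 10 | [2,5-bis(tert-butyldimethylsilyloxy)-3-methylphenyl]trimethylstannane | Cc1cc(O[Si](C)(C)C(C)(C)C)cc([Sn](C)(C)C)c1O[Si](C)(C)C(C)(C)C
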